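**Retrosynthetic overview**
- 11 ⇒ 10 ⇒ 9: the formyl group is traced back through the carbinol to a methyl ester, an adjustment of oxidation state only.
- 9 ⇒ 2 + 5 + 4: the pyrrole is cut at N1=C5, C2–C3 and C4–C5. The strategy rests on N1, C2 and the exocyclic carbonyl carbon being a glycine N–Cα–C(=O) unit, and on C5 with its C19 chain being the carbonyl carbon of a C20 fatty aldehyde. Only C3–C4 is missing; disulfone 4 supplies it as an acetylene equivalent whose two sulfonyl groups leave as sulfinate to aromatise the ring.
- 2 ⇒ 1 by alcohol oxidation; 5 is released from its hydrochloride 3 in the flask.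
- Ring order: the pyrrole is the only ring and is formed in step 2.

Key step: step 2

Remark: the target has no stereocentre and no stereogenic double bond, so it is a single achiral compound; the stereocentres of 7 and 8 are transient and are left uncontrolled.

**Step 1**
Reactants: 1 icosan-1-ol
Product: 2 icosanal
Conditions: TEMPO (10 mol %), PhI(OAc)2 (1.1 equiv), CH2Cl2, 25–30 °C; aldehyde used freshly prepared
Reagents that add atoms: none
Why: The oxoammonium-mediated TEMPO/PhI(OAc)2 oxidation of a primary alcohol should stop at the aldehyde under anhydrous conditions, at a temperature where the waxy C20 alcohol stays dissolved.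

**Step 2**
Reactants: 2 icosanal, 3 glycine methyl ester hydrochloride, 4 (E)-1,2-bis(phenylsulfonyl)ethene
Product: 9 methyl 5-nonadecyl-1H-pyrrole-2-carboxylate, via glycine methyl ester 5 (not isolated), via imino ester 6 (not isolated), via bis-sulfonyl pyrrolidine 7 (not isolated), via sulfonyl pyrroline 8 (not isolated)
Conditions: (i) 2 (1.05 equiv), 3 (1.0 equiv), Et3N (1.0 equiv), MgSO4, CH2Cl2, 0 °C → rt; solvent exchanged to THF and filtered under Ar (MgSO4 and Et3N·HCl removed); (ii) 4 (1.0 equiv), AgOAc (10 mol %), PPh3 (11 mol %), Et3N (20 mol %), THF, rt, dark; (iii) DBU (3 equiv), rt → 40 °C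
Reagents that add atoms: none
Why: Condensation of 2 with the liberated amine 5 gives aldimine 6, whose N,O-chelation to Ag(I) acidifies only the glycine CH2 so that Et3N forms the metallo-azomethine ylide; this adds across the doubly activated alkene 4 to give pyrrolidine 7, and DBU then expels two benzenesulfinates by E1cB-type eliminations (through 8, drawn for first loss of the C3 sulfinate; a regioisomeric vinyl sulfone would converge on the same product) and tautomerisation to pyrrole 9, the two sulfinate losses supplying both oxidation levels so that no oxidant is needed. The closest known reaction type is the silver- or copper-catalysed 1,3-dipolar cycloaddition of α-imino esters to bis-sulfonyl ethylenes followed by base-induced aromatisation, together with silver-catalysed three-component couplings of enolisable aldehydes, glycine derivatives and electron-poor alkenes. The single ring is closed in an intermolecular [3+2] mode, C2–C3 and C4–C5 being formed on the C2–N1=C5 dipole; in the stepwise limit this is a Michael addition followed by a 5-endo-trig Mannich closure. The four stereocentres of 7 (2,5-cis expected from the W-shaped ylide, 3,4-trans from the E-alkene) need no controlling element because all are destroyed on aromatisation. The step needs chemoselectivity: the ylide must be trapped faster than the enolisable aldimine tautomerises or self-condenses, and no primary amine may remain to add to 4 and no chloride to precipitate the silver. This is secured by the slight excess of 2, by completing imine formation and filtering off the ammonium chloride before silver and 4 are added, and by the high electrophilicity of 4; regiochemistry does not arise because the two alkene carbons of 4 are equivalent.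

**Step 3**
Reactants: 9 methyl 5-nonadecyl-1H-pyrrole-2-carboxylate
Product: 10 (5-nonadecyl-1H-pyrrol-2-yl)methanol
Conditions: LiAlH4 (2.5 equiv), THF, 0 °C → rt; H2O, 15 % aq NaOH, H2O work-up; crude carbinol used at once
Reagents that add atoms: none
Why: Hydride reduction of the ester with LiAlH4 should give the primary alcohol after N–H deprotonation, and holding the temperature at or below rt with a basic work-up avoids azafulvene-mediated over-reduction and acid-triggered oligomerisation of the pyrrolylcarbinol.

**Step 4**
Reactants: 10 (5-nonadecyl-1H-pyrrol-2-yl)methanol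
Product: 11 5-nonadecyl-1H-pyrrole-2-carbaldehyde
Conditions: activated MnO2 (15 equiv), CH2Cl2, rt; filtration through Celite
Reagents that add atoms: none
Why: The MnO2 oxidation of a benzylic-type heteroaryl carbinol should give the aldehyde chemoselectively, and the 2-formylpyrrole formed is a vinylogous formamide that resists further oxidation.

**Compound list**
1 | icosan-1-ol | CCCCCCCCCCCCCCCCCCCCO | starting material
2 | icosanal | CCCCCCCCCCCCCCCCCCCC=O | intermediate
3 | glycine methyl ester hydrochloride | COC(=O)CN.Cl | starting material
4 | (E)-1,2-bis(phenylsulfonyl)ethene | O=S(=O)(/C=C/S(=O)(=O)c1ccccc1)c1ccccc1 | starting material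
5 | glycine methyl ester (free base, formed in the flask) | COC(=O)CN | intermediate
6 | methyl N-[(E)-icosylidene]glycinate (not isolated) | CCCCCCCCCCCCCCCCCCC/C=N/CC(=O)OC | intermediate
7 | methyl 5-nonadecyl-3,4-bis(phenylsulfonyl)pyrrolidine-2-carboxylate (racemic diastereomer mixture, not isolated) | CCCCCCCCCCCCCCCCCCCC1NC(C(=O)OC)C(S(=O)(=O)c2ccccc2)C1S(=O)(=O)c1ccccc1 | intermediate
8 | methyl 5-nonadecyl-4-(phenylsulfonyl)-4,5-dihydro-1H-pyrrole-2-carboxylate (racemic, not isolated) | CCCCCCCCCCCCCCCCCCCC1NC(C(=O)OC)=CC1S(=O)(=O)c1ccccc1 | intermediate
9 | methyl 5-nonadecyl-1H-pyrrole-2-carboxylate | CCCCCCCCCCCCCCCCCCCc1ccc(C(=O)OC)[nH]1 | intermediate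
10 | (5-nonadecyl-1H-pyrrol-2-yl)methanol | CCCCCCCCCCCCCCCCCCCc1ccc(CO)[nH]1 | intermediate
11 | 5-nonadecyl-1H-pyrrole-2-carbaldehyde | CCCCCCCCCCCCCCCCCCCc1ccc(C=O)[nH]1 | target

**Total step count:** 4
**Longest linear sequence:** 4 steps (1 → 2 → 9 → 10 → 11)

**Steps most likely to fail**

Step 2. The enolisable aldimine may tautomerise to its enamine or self-condense in an aldol-type manner faster than the silver ylide is trapped. Incomplete imine formation would also leave primary amine to add to the disulfone, and residual chloride would take the silver out of the cycle. The fallback sets out from 2 and returns to the route at 11, closing the ring by Paal–Knorr condensation instead. The Grignard reagent from 2-(2-bromoethyl)-1,3-dioxolane (Mg, THF, below 30 °C) is added to 2 to give 1-(1,3-dioxolan-2-yl)docosan-3-ol F1. Dess–Martin oxidation (CH2Cl2, NaHCO3, rt) should give 1-(1,3-dioxolan-2-yl)docosan-3-one F2. Heating F2 with NH4OAc in AcOH unmasks the aldehyde and condenses the 1,4-dicarbonyl unit to 2-nonadecyl-1H-pyrrole F3. Vilsmeier–Haack formylation (POCl3, DMF, 0 °C → rt) at the free α-position gives N,N-dimethyl-1-(5-nonadecyl-1H-pyrrol-2-yl)methaniminium chloride F4, which aqueous NaOAc hydrolyses to 11.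

Step 3. After the first hydride transfers the N-metallated pyrrolylmethoxide may lose its aluminate oxygen to an azafulvene that takes up further hydride, which is over-reduction to the 2-methylpyrrole. The carbinol may also oligomerise during work-up. The fallback sets out from 9 and returns at 11 without passing through 10. Aminolysis of 9 with Me(MeO)NH·HCl and AlMe3 (toluene, 0 → 60 °C) gives N-methoxy-N-methyl-5-nonadecyl-1H-pyrrole-2-carboxamide F5. LiAlH4 (THF, −40 → 0 °C) then delivers a single hydride, and the chelated tetrahedral intermediate releases 11 only on aqueous work-up.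

Step 4. The electron-rich pyrrolylcarbinol may ionise on the mildly acidic oxide surface to an azafulvenium ion and self-condense to dipyrromethane-type oligomers before the heterogeneous oxidation is complete. The fallback sets out from 9 and returns at 11 by a McFadyen–Stevens sequence that never forms the carbinol. Hydrazinolysis (N2H4·H2O, EtOH, reflux) gives 5-nonadecyl-1H-pyrrole-2-carbohydrazide F6. TsCl in pyridine at 0 °C gives N'-(4-methylphenylsulfonyl)-5-nonadecyl-1H-pyrrole-2-carbohydrazide F7. Brief heating of F7 with Na2CO3 in ethylene glycol at 150–160 °C should expel sulfinate and nitrogen to give 11.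

**Further compounds**
F1 | step 2 | 1-(1,3-dioxolan-2-yl)docosan-3-ol (racemic) | CCCCCCCCCCCCCCCCCCCC(O)CCC1OCCO1
F2 | step 2 | 1-(1,3-dioxolan-2-yl)docosan-3-one | CCCCCCCCCCCCCCCCCCCC(=O)CCC1OCCO1
F3 | step 2 | 2-nonadecyl-1H-pyrrole | CCCCCCCCCCCCCCCCCCCc1ccc[nH]1
F4 | step 2 | N,N-dimethyl-1-(5-nonadecyl-1H-pyrrol-2-yl)methaniminium chloride | CCCCCCCCCCCCCCCCCCCc1ccc(C=[N+](C)C)[nH]1.[Cl-]
F5 | step 3 | N-methoxy-N-methyl-5-nonadecyl-1H-pyrrole-2-carboxamide | CCCCCCCCCCCCCCCCCCCc1ccc(C(=O)N(C)OC)[nH]1
F6 | step 4 | 5-nonadecyl-1H-pyrrole-2-carbohydrazide | CCCCCCCCCCCCCCCCCCCc1ccc(C(=O)NN)[nH]1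
F7 | step 4 | N'-(4-methylphenylsulfonyl)-5-nonadecyl-1H-pyrrole-2-carbohydrazide | CCCCCCCCCCCCCCCCCCCc1ccc(C(=O)NNS(=O)(=O)c2ccc(C)cc2)[nH]1
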